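## Retrosynthetic overview

1. Numbering: benzofuran (O1, C2, C3, C3a, C4–C7, C7a); ring A = benzo ring, ring B = dihydrofuran ring, ring C = dimethoxyphenyl ring. Target 15 ⇒ aldehyde 12 (the C5 acrylic acid is made last by Knoevenagel–Doebner condensation) ⇒ nitrile ester 10 (one hydride reduction turns the C3 ester into CH2OH and the C5 nitrile into CHO; MOM removal).
2. 10 ⇒ fluoroarene ester 6 + veratraldehyde 7: one catalytic asymmetric aldol/SNAr annulation forms the C2–C3 and O1–C7a bonds, closes ring B and sets C2 and C3.
3. Enabling feature: in ring A the oxygen-bearing C7a is para to C5, so with the first acrylic-acid carbon held as a nitrile on C5, a fluorine on C7a is displaceable by SNAr. C3 is alpha to the hydroxymethyl carbon, so with that carbon held as an ester, C3 is an enolate carbon and an epimerisable centre.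
4. 6 ⇒ 3-bromo-4-fluorobenzonitrile 1: C–H borylation/oxidation next to fluorine (the C7 oxygen), MOM protection, Negishi coupling with a Reformatsky reagent (C3 and its ester).
5. Ring order: rings A and C are bought as benzene rings; ring B is the only ring formed, in step 4.

Key step: step 4

Assumption: the cinchonidine-derived ammonium salt is taken to give the (2R) series; its sense of induction in this new reaction cannot be predicted with certainty, and in the opposite case the pseudoenantiomeric cinchonine-derived salt is used with nothing else changed.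

## Route

Step 1
Reactants: 1 3-bromo-4-fluorobenzonitrile
Product: 3 3-bromo-4-fluoro-5-hydroxybenzonitrile, via aryl boronate 2 (not isolated)
Conditions: [Ir(OMe)(cod)]2 (1.5 mol%), 4,4'-di-tert-butyl-2,2'-bipyridine (3 mol%), B2pin2 (1.0 equiv), THF, 60 °C; then KHSO5 (Oxone), acetone–H2O, 25 °C
Reagents that add atoms: potassium peroxymonosulfate KHSO5, [K+].[O-]S(=O)(=O)OO
Why: Iridium-catalysed aromatic C–H borylation is sterically controlled, so the C–H flanked by bromine and nitrile is excluded and the C–H next to the small, acidifying fluorine should be preferred over the one next to the nitrile, and the C–B bond of 2 is then oxidised to C–OH by peroxymonosulfate at the same position; no stereocentre is formed.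

Step 2
Reactants: 3 3-bromo-4-fluoro-5-hydroxybenzonitrile
Product: 4 3-bromo-4-fluoro-5-(methoxymethoxy)benzonitrile
Conditions: MOMCl (1.3 equiv), i-Pr2NEt (1.5 equiv), CH2Cl2, 0 → 25 °C
Reagents that add atoms: chloromethyl methyl ether (MOMCl), COCCl
Why: Williamson-type O-alkylation of the acidic fluorophenol gives the MOM acetal, which is stable to the zinc reagent, hydroxide and hydride used later and keeps O7 from becoming a ring-deactivating phenoxide in step 4; no stereocentre is formed.

Step 3
Reactants: 4 3-bromo-4-fluoro-5-(methoxymethoxy)benzonitrile; 5 (2-tert-butoxy-2-oxoethyl)zinc bromide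
Product: 6 tert-butyl 2-[5-cyano-2-fluoro-3-(methoxymethoxy)phenyl]acetate
Conditions: Pd2(dba)3 (1 mol%), XPhos (4 mol%), THF, 60 °C
Reagents that add atoms: none
Why: Palladium-catalysed Negishi coupling of the Reformatsky zinc enolate (ester alpha-arylation) should take place at the C–Br bond of the electron-poor arene, and the weakly basic zinc enolate leaves the nitrile, the MOM ether and the SNAr-active C–F bond untouched; no stereocentre is formed.

Step 4
Reactants: 6 tert-butyl 2-[5-cyano-2-fluoro-3-(methoxymethoxy)phenyl]acetate; 7 3,4-dimethoxybenzaldehyde (veratraldehyde)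
Product: 10 tert-butyl (2R,3R)-5-cyano-2-(3,4-dimethoxyphenyl)-7-(methoxymethoxy)-2,3-dihydro-1-benzofuran-3-carboxylate, via aldol adduct 8 (not isolated), via cis ester 9 (not isolated)
Conditions: O-allyl-N-(9-anthracenylmethyl)cinchonidinium bromide (10 mol%), CsOH·H2O (1.5 equiv), toluene, −40 → 0 °C
Reagents that add atoms: none
Why: Proposed new method: under solid–liquid phase-transfer conditions the chiral ammonium enolate of 6 (its CH2 is about as acidic as that of the arylacetonitriles routinely deprotonated in this way) adds to aldehyde 7 (C2–C3 bond), and the ammonium alkoxide of 8 then displaces fluoride at C7a by addition–elimination (O1–C7a bond), the negative charge of the transition state being delocalised into the para nitrile. The closest known reaction types are the asymmetric phase-transfer Darzens condensation, in which a reversibly formed aldolate is closed by intramolecular O-alkylation inside a chiral ion pair, and tandem condensation/SNAr ring closures of ortho-fluoroaryl carbon acids; here O-arylation takes the place of O-alkylation and a five-membered ring that of the epoxide. Ring B closes by 5-exo-trig ipso attack of the alkoxide on the aromatic carbon, the ring A π-bond that takes up the charge lying outside the new ring. C2 is controlled by the chiral cation, either in the aldol addition or, if that addition is reversible as expected for a stabilised ester enolate, by Curtin–Hammett selection of the (R)-aldolate in the irreversible ring closure; C3 is controlled thermodynamically, because the ester alpha-position equilibrates under the basic conditions and cis ester 9 (from the anti aldolate) drains into the 2,3-trans ester 10. The step needs the aldolate oxygen to attack C7a, and not the enolate carbon or enolate oxygen of 6, hydroxide or a second molecule: the enolate is consumed by the faster carbonyl addition and is held in the ring plane away from the π-face of C7a, hydroxide stays in the solid phase, and only the tethered sp3 alkoxide reaches C7a through a five-membered transition state. The MOM group keeps O7 from becoming a phenoxide, which would switch off the SNAr, and the tert-butyl ester resists the base.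

Step 5
Reactants: 10 tert-butyl (2R,3R)-5-cyano-2-(3,4-dimethoxyphenyl)-7-(methoxymethoxy)-2,3-dihydro-1-benzofuran-3-carboxylate
Product: 11 (2R,3S)-2-(3,4-dimethoxyphenyl)-3-(hydroxymethyl)-7-(methoxymethoxy)-2,3-dihydro-1-benzofuran-5-carbaldehyde
Conditions: DIBAL-H (i-Bu2AlH, 6 equiv), CH2Cl2, −78 → 0 °C; then aq. potassium sodium tartrate, 25 °C
Reagents that add atoms: water, O
Why: Hydride reduction with i-Bu2AlH takes the tert-butyl ester to the primary alcohol and the aryl nitrile only to the aldehyde oxidation level, released on aqueous work-up, while the aryl ethers and the MOM acetal are inert at 0 °C; C2 is not acidic and C3 already has the stable trans arrangement, so no stereocentre should change (the C3 descriptor changes from R to S only because CH2OH ranks below C2).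

Step 6
Reactants: 11 (2R,3S)-2-(3,4-dimethoxyphenyl)-3-(hydroxymethyl)-7-(methoxymethoxy)-2,3-dihydro-1-benzofuran-5-carbaldehyde
Product: 12 (2R,3S)-2-(3,4-dimethoxyphenyl)-7-hydroxy-3-(hydroxymethyl)-2,3-dihydro-1-benzofuran-5-carbaldehyde
Conditions: 2 M aq. HCl, THF, 25 °C
Reagents that add atoms: none
Why: Acid-catalysed hydrolysis of the aryl MOM acetal frees the C7 phenol under conditions that should leave the benzylic C2–O1 bond intact, because O1 is deactivated by the para formyl group; no stereocentre is touched.

Step 7
Reactants: 12 (2R,3S)-2-(3,4-dimethoxyphenyl)-7-hydroxy-3-(hydroxymethyl)-2,3-dihydro-1-benzofuran-5-carbaldehyde; 13 malonic acid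
Product: 15 (2E)-3-[(2R,3S)-2-(3,4-dimethoxyphenyl)-7-hydroxy-3-(hydroxymethyl)-2,3-dihydro-1-benzofuran-5-yl]prop-2-enoic acid, via arylidenemalonic acid 14 (not isolated)
Conditions: pyridine, piperidine (0.1 equiv), 90 °C; then 1 M aq. HCl, 0 °C
Reagents that add atoms: none
Why: Knoevenagel condensation in the Doebner modification gives arylidenemalonic acid 14, which loses carbon dioxide in hot pyridine to the thermodynamically preferred (E)-acrylic acid, as is usual for 3-hydroxy-4-alkoxybenzaldehydes; the stereocentres are remote and not acidic.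

## Compound list

1 | 3-bromo-4-fluorobenzonitrile | N#Cc1ccc(F)c(Br)c1 | starting material
2 | 3-bromo-4-fluoro-5-(4,4,5,5-tetramethyl-1,3,2-dioxaborolan-2-yl)benzonitrile (aryl boronate) | N#Cc1cc(Br)c(F)c(B2OC(C)(C)C(C)(C)O2)c1 | intermediate
3 | 3-bromo-4-fluoro-5-hydroxybenzonitrile | N#Cc1cc(O)c(F)c(Br)c1 | intermediate
4 | 3-bromo-4-fluoro-5-(methoxymethoxy)benzonitrile | COCOc1cc(C#N)cc(Br)c1F | intermediate
5 | (2-tert-butoxy-2-oxoethyl)zinc bromide | CC(C)(C)OC(=O)C[Zn]Br | starting material
6 | tert-butyl 2-[5-cyano-2-fluoro-3-(methoxymethoxy)phenyl]acetate | CC(C)(C)OC(=O)Cc1cc(C#N)cc(OCOC)c1F | intermediate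
7 | 3,4-dimethoxybenzaldehyde | COc1ccc(C=O)cc1OC | starting material
8 | tert-butyl (3R)-2-[5-cyano-2-fluoro-3-(methoxymethoxy)phenyl]-3-(3,4-dimethoxyphenyl)-3-hydroxypropanoate (aldol adduct, both C2 epimers, present as its ammonium alkoxide) | COc1ccc([C@H](O)C(C(=O)OC(C)(C)C)c2cc(C#N)cc(OCOC)c2F)cc1OC | intermediate
9 | tert-butyl (2R,3S)-5-cyano-2-(3,4-dimethoxyphenyl)-7-(methoxymethoxy)-2,3-dihydro-1-benzofuran-3-carboxylate (cis ester) | COc1ccc([C@@H]2Oc3c(OCOC)cc(C#N)cc3[C@@H]2C(=O)OC(C)(C)C)cc1OC | intermediate
10 | tert-butyl (2R,3R)-5-cyano-2-(3,4-dimethoxyphenyl)-7-(methoxymethoxy)-2,3-dihydro-1-benzofuran-3-carboxylate (trans ester) | COc1ccc([C@@H]2Oc3c(OCOC)cc(C#N)cc3[C@H]2C(=O)OC(C)(C)C)cc1OC | intermediate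
11 | (2R,3S)-2-(3,4-dimethoxyphenyl)-3-(hydroxymethyl)-7-(methoxymethoxy)-2,3-dihydro-1-benzofuran-5-carbaldehyde | COc1ccc([C@@H]2Oc3c(OCOC)cc(C=O)cc3[C@H]2CO)cc1OC | intermediate
12 | (2R,3S)-2-(3,4-dimethoxyphenyl)-7-hydroxy-3-(hydroxymethyl)-2,3-dihydro-1-benzofuran-5-carbaldehyde | COc1ccc([C@@H]2Oc3c(O)cc(C=O)cc3[C@H]2CO)cc1OC | intermediate
13 | malonic acid | OC(=O)CC(=O)O | starting material
14 | 2-{[(2R,3S)-2-(3,4-dimethoxyphenyl)-7-hydroxy-3-(hydroxymethyl)-2,3-dihydro-1-benzofuran-5-yl]methylidene}propanedioic acid | COc1ccc([C@@H]2Oc3c(O)cc(C=C(C(=O)O)C(=O)O)cc3[C@H]2CO)cc1OC | intermediate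
15 | (2E)-3-[(2R,3S)-2-(3,4-dimethoxyphenyl)-7-hydroxy-3-(hydroxymethyl)-2,3-dihydro-1-benzofuran-5-yl]prop-2-enoic acid (CNP0193199.1) | COc1ccc([C@@H]2Oc3c(O)cc(/C=C/C(=O)O)cc3[C@H]2CO)cc1OC | target

## Summary and risks

Total step count: 7. Longest linear sequence: 7 steps (1 to 15).

Steps most likely to fail:

Step 4 (Proposed new method). The ring closure inside the ion pair may not discriminate well enough between the two aldolates, or a racemic reaction at the surface of the solid base may compete, so that 10 forms with low enantiomeric purity. Retro-aldol cleavage followed by dehydration to the stilbene ester, and base-induced ring opening of 10 at C2–O1, are further loss channels. The fallback uses an auxiliary-controlled aldol and a separate SNAr ring closure; it sets out from 4 and comes back at 12. Negishi coupling of 4 with the Reformatsky reagent made from (R)-4-benzyl-3-(bromoacetyl)-1,3-oxazolidin-2-one and zinc dust (Pd2(dba)3, XPhos, THF) would give the arylacetyl imide F1. Evans syn aldol addition to 7 (n-Bu2BOTf, i-Pr2NEt, CH2Cl2, −78 → 0 °C, H2O2 work-up) should give the (2R,3R) syn aldol F2 through the Zimmerman–Traxler chair of the Z boron enolate, both centres being fixed by the auxiliary. LiBH4 (THF, 0 °C) removes the auxiliary to give the (1R,2S) diol F3, and TrCl in pyridine protects the primary hydroxyl as the trityl ether F4, which can neither migrate nor suffer retro-aldol cleavage. KN(SiMe3)2 (THF, −78 → 0 °C) then closes ring B by SNAr of the secondary alkoxide to the 2,3-trans nitrile F5 (a syn aldol gives the trans ring directly). i-Bu2AlH as in step 5 gives the aldehyde F6, and the conditions of step 6 remove trityl and MOM together to return to 12.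

Step 5. The hindered tert-butyl ester may be reduced only slowly, so that forcing the reaction takes the nitrile past the aldehyde level to the benzylic amine or leaves the C3 carbon at the aldehyde level. The fallback replaces the one global reduction by two chemoselective ones; it sets out from 10 and comes back at 11. LiBH4 with methanol in THF at 50 °C, which does not touch aryl nitriles, would reduce only the ester and give the hydroxymethyl nitrile F7. i-Bu2AlH (2.2 equiv, toluene, −78 °C, then aqueous work-up) then takes the nitrile alone to aldehyde 11.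

Step 1. Borylation may take place in part at the C–H next to the nitrile, and the regioisomeric phenols may be hard to separate. The fallback fixes the position by electrophilic substitution before boron is introduced; it sets out from 1 and comes back at 2. Iodination with N-iodosuccinimide in CF3SO3H should go to the only position that is ortho to fluorine and meta to the nitrile and give 3-bromo-4-fluoro-5-iodobenzonitrile F8. Miyaura borylation at the more reactive C–I bond (PdCl2(dppf), B2pin2, KOAc, dioxane, 80 °C) gives boronate 2, which is oxidised to 3 as in step 1.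

Further compounds
F1 | step 4 | (4R)-4-benzyl-3-{[5-cyano-2-fluoro-3-(methoxymethoxy)phenyl]acetyl}-1,3-oxazolidin-2-one | O=C(Cc1cc(C#N)cc(OCOC)c1F)N1C(=O)OC[C@H]1Cc1ccccc1
F2 | step 4 | (4R)-4-benzyl-3-[(2R,3R)-2-[5-cyano-2-fluoro-3-(methoxymethoxy)phenyl]-3-(3,4-dimethoxyphenyl)-3-hydroxypropanoyl]-1,3-oxazolidin-2-one | COc1ccc([C@H](O)[C@H](C(=O)N2C(=O)OC[C@H]2Cc2ccccc2)c2cc(C#N)cc(OCOC)c2F)cc1OC
F3 | step 4 | 3-[(1R,2S)-1-(3,4-dimethoxyphenyl)-1,3-dihydroxypropan-2-yl]-4-fluoro-5-(methoxymethoxy)benzonitrile | COc1ccc([C@H](O)[C@H](CO)c2cc(C#N)cc(OCOC)c2F)cc1OC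
F4 | step 4 | 3-[(1R,2S)-1-(3,4-dimethoxyphenyl)-1-hydroxy-3-(triphenylmethoxy)propan-2-yl]-4-fluoro-5-(methoxymethoxy)benzonitrile | COc1ccc([C@H](O)[C@H](COC(c2ccccc2)(c2ccccc2)c2ccccc2)c2cc(C#N)cc(OCOC)c2F)cc1OC
F5 | step 4 | (2R,3S)-2-(3,4-dimethoxyphenyl)-7-(methoxymethoxy)-3-[(triphenylmethoxy)methyl]-2,3-dihydro-1-benzofuran-5-carbonitrile | COc1ccc([C@@H]2Oc3c(OCOC)cc(C#N)cc3[C@H]2COC(c2ccccc2)(c2ccccc2)c2ccccc2)cc1OC
F6 | step 4 | (2R,3S)-2-(3,4-dimethoxyphenyl)-7-(methoxymethoxy)-3-[(triphenylmethoxy)methyl]-2,3-dihydro-1-benzofuran-5-carbaldehyde | COc1ccc([C@@H]2Oc3c(OCOC)cc(C=O)cc3[C@H]2COC(c2ccccc2)(c2ccccc2)c2ccccc2)cc1OC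
F7 | step 5 | (2R,3S)-2-(3,4-dimethoxyphenyl)-3-(hydroxymethyl)-7-(methoxymethoxy)-2,3-dihydro-1-benzofuran-5-carbonitrile | COc1ccc([C@@H]2Oc3c(OCOC)cc(C#N)cc3[C@H]2CO)cc1OC
F8 | step 1 | 3-bromo-4-fluoro-5-iodobenzonitrile | N#Cc1cc(Br)c(F)c(I)c1
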